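## Structural features

α-Onocerin is a C2-symmetric C30 seco-triterpene diol built from two identical trans-decalin units (rings A/B and A'/B') whose C9 and C13 are joined by the two-carbon bridge C11–C12; in the numbering used throughout, C13, C14, C17, C18, C21 and C22 are the symmetry partners of C9, C8, C5, C10, C3 and C4. Each decalin carries four stereocentres in a row: C3 (equatorial 3β-hydroxyl, S), C5 (R), the quaternary C10 (β-methyl, R) and C9 (S, α-hydrogen, bridge equatorial), with C3 and C5 separated only by the quaternary, non-stereogenic C4 that bears the gem-dimethyl group. C8 and C14 each carry an exocyclic methylene group next to the allylic methine C9 or C13. These 1,1-disubstituted alkenes are the fragile part, because acid moves them into the ring; they should therefore be made late and the final deprotection must be non-acidic. The real difficulty is the congested array C4 (quaternary)–C5 (tertiary)–C10 (quaternary) in each ring A, together with the need to build both halves in the same absolute sense, since opposite senses give a meso diastereomer. C9 and C13 are no separate problem: α to a C8 or C14 ketone they are epimerisable, and the natural configuration is the equatorial, more stable one. The key step exploits the fact that in ring A the bonds C1–C10 and C4–C5 flank the C5–C10 bond. C5–C10 with its cis C10-methyl/C6 relationship is the trace of an E-α-methyl enone, and C1–C2–C3(O)–C4(CH3)2 is the trace of a 3-silyloxy-4-methylpenta-1,3-diene, so both rings A can be closed on one bis(enone) whose ketone carbons C9 and C13 belong to a single succinyl unit.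

## Logic of the disconnections

**16 ⇒ 15 ⇒ 14.** The two exocyclic C=CH2 bonds at C8 and C14 are cut, and the two hydroxyl groups are masked as silyl ethers. The cut is placed here because these alkenes are the acid-sensitive groups, and because a ketone at C8/C14 makes C9/C13 epimerisable, so their configuration needs no control of its own. Two carbons and the most fragile functionality are removed. The forward steps must methylenate two hindered, enolisable ketones and then desilylate without acid.

**14 ⇒ 12 (through 13).** The ring B bonds C8–C9 and C13–C14 are cut, so that C9/C13 become ketone carbons and C8/C14 ester carbons; 13 is the enol ether that connects the two oxidation patterns. This is the one ring B bond whose removal places an acyl group on the quaternary C10 and reveals the succinyl unit C9–C11–C12–C13. Two rings disappear and a bis(decalin) becomes two monocyclic rings A on an open chain. The forward reductive coupling must pair each ketone with its own ester through a six-membered ring, and not the two ketones with each other.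

**12 ⇒ 11 ⇒ 10 ⇒ 9.** At C3 and C21 the O–Si bond is removed (11), the carbinol is taken back to the ketone (10) and the ketone is written as its C2=C3 silyl enol ether (9). No skeletal bond is cut; the purpose is to expose a cyclohexene with an enol ether oxygen at C3, the retron of a silyloxydiene cycloaddition, and to leave C3 to substrate control. The forward reduction must select the ring ketones over the C9/C13 ketones and deliver hydride to the α face.

**9 ⇒ 8 + two molecules of 2.** The bonds C1–C10 and C4–C5 are cut in both halves. The cut is made here because these bonds flank C5–C10, whose substituent pattern is that of an E enone, and because C3–O and the C4 gem-dimethyl group map onto the diene. This removes two rings, four C–C bonds and four stereocentres, including both quaternary ones, and leaves three achiral components. The forward step must be regioselective (C4 to C5), must transfer the enone geometry, and must choose the same enone face twice.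

**8 ⇒ 6 + two molecules of 7.** Both C5=C10 double bonds are cut. The linear C14 diester falls into a symmetrical C8 core and two C4 aldehyde esters. The forward olefination must give the E geometry at both alkenes, since that geometry becomes the C5/C10 relative configuration.

**6 ⇒ 3 + 4 (through 5).** The acyl–ylide bonds C9–C10 and C13–C18 are cut, which returns a four-carbon diacid chloride and a two-carbon phosphonium salt. The forward double acylation must stay intermolecular at both acid chloride functions and needs a second equivalent of 5 per acyl group as base.

**2 ⇒ 1.** The O–Si bond is cut. The ketone has a single enolisable hydrogen, so the only demand on the forward step is that the vinyl ketone survives the conditions.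

## Other disconnections considered

**Alternative 1:** The cut removes C8–C9 and C13–C14 while C8 and C14 stay joined, so that a temporary ring C is created and later destroyed.
- **Forward step.** Heating the 14-membered macrocycle A2 should give the pentacyclic 1,4-cyclohexadiene A1 by transannular [4+2] addition, closing rings B, C and B' at once. In A2 the two ring A units are linked by the E,E-diene C9=C11–C12=C13 and by the tether C6–C7–C8≡C14–C15–C16.
- **Follow-up.** Hydrogenation of C11=C12 and oxidative cleavage of C8=C14 would lead to 14 of the chosen route.
- **In favour.** The step needs no reagent. The C3 oxygen travels as a silyl ether from the start. The cis relationship of H9 and H13 that suprafacial addition must give is harmless, because both centres become epimerisable after the cleavage. No carbonyl–carbonyl coupling in the presence of a 1,4-diketone is required. On ring B formation and on predictability of mechanism (concerted, pericyclic, no new catalyst–substrate pairing) this plan is the equal or the better of the chosen one.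
- **Against.** The real problem, the enantiopure C4–C5–C10 array with its quaternary carbon, is only moved into the synthesis of the ring A units of A2, which the chosen key step solves directly. A2 also needs a macrocyclisation. The alkyne and diene are both unactivated and the diene termini are attached to quaternary carbons, so forcing temperatures are to be expected. A 1,4-cyclohexadiene with two doubly allylic C–H bonds such as A1 tends to aromatise under such conditions, which would erase C9/C13 and block the cleavage.
- **Comparison.** On structure both plans meet at 14, but the chosen step creates four lasting stereocentres and the transannular step none. On step economy the chosen plan is clearly shorter, because assembling A2 and excising ring C again costs many operations.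

**Alternative 2:** The cut is C1–C10 in both halves, made on preformed ring B cyclohexanones.
- **Forward step.** Pd2(dba)3 (zerovalent palladium) with t-Bu-PHOX should ionise both allyl enol carbonates of A4, release CO2 and allylate each enolate at C10, giving the bis(2-allyl-2-methylcyclohexanone) A3.
- **In favour.** The reaction type is established for enol carbonates of 2-alkylcyclohexanones, with regiodefined enolates and neutral conditions that tolerate the ketals. On precedent for the catalyst-controlled creation of the quaternary centre this plan is the better one. It shares with the chosen plan the statistical advantage of two independent catalyst-controlled events on one substrate.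
- **Against.** A4 must already contain C9 and C13 as enantiopure stereocentres next to the reacting carbons, and their origin is a separate problem. The tetrasubstituted enolate is flanked by the C9 branch and the C8 ketal, a hindered situation for this catalysis, with a matched/mismatched question on top. Only one bond per half and no ring is formed. Ring A must still be annulated from the allyl group and the C5 ketone, which means introducing C4 with its gem-dimethyl group, the C3 oxygen and the trans C5 hydrogen; the congested C4–C5 bond is still to be made.
- **Comparison.** On structure the chosen step delivers complete rings A with C5 and C10, whereas this one delivers C10 alone. On mechanism both rely on catalyst control, with the alternative on firmer ground. On step economy the chosen plan is much shorter.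

**Alternative 3:** The cut is C6–C7 and C15–C16, between preformed rings A and a linchpin that holds C7–C9, the bridge and C13–C15.
- **Forward step.** Fourfold deprotonation of diethyl 2,5-diacetyladipate A6 and alkylation of both terminal methyl carbons by the ring A allylic bromide A7 should give the bis(β-keto ester) A5.
- **Follow-up.** Acid-induced closure of each keto ester onto the C5=C10 alkene and decarboxylation would again reach the stage of 14.
- **In favour.** It is a three-component, C2-symmetric convergence equal to that of the chosen plan. The key alkylation is classical γ-alkylation of β-keto ester dianions and is more secure than the chosen key step. Both halves come from one enantiopure building block with a single stereocentre (C3), so no meso issue arises in the key step itself. On these two points it is the better plan.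
- **Against.** The key step has no stereochemical content. C5, C10 and C9 are created afterwards in a cationic ring closure in which the face of protonation of the tetrasubstituted alkene is steered only by the remote C3 silyloxy group, twice, so the diastereomer problem returns there. That closure must join C9, which carries ester, acyl and bridge, to the quaternary C10, in competition with O-cyclisation of the enol to a cyclic enol ether and with loss of the acid-labile silyl ether. A7 needs its own asymmetric synthesis.
- **Comparison.** On structure the alternative keeps ring A intact while the chosen plan builds it. On mechanism the alternative relies on substrate-controlled cation chemistry, the chosen plan on geometry transfer plus catalyst control. Step economy is about equal.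

Key step: step 4

Assumption 1: 4-methylpent-1-en-3-one (1) is taken as purchasable in stabilised form and is distilled before use.
Assumption 2: the oxazaborolidinium ion from one enantiomer of α,α-diphenylprolinol is taken to expose the C5-Re/C10-Si face of the bound enone; that enantiomer is identified in a first screen and the route is written for it.

## Steps

Step 1
Reactants: 1 4-methylpent-1-en-3-one
Product: 2 4-methyl-3-(triisopropylsilyloxy)penta-1,3-diene
Conditions: i-Pr3SiOSO2CF3, Et3N, Et2O, 0 °C
Reagents that add atoms: triisopropylsilyl trifluoromethanesulfonate, CC(C)[Si](C(C)C)(C(C)C)OS(=O)(=O)C(F)(F)F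
Why: Soft enolisation (silyl triflate/amine): the only enolisable hydrogen is the isopropyl methine, so a single, fully substituted silyl dienol ether should form. The triisopropylsilyl group is preferred to a smaller silyl group because it resists silyl transfer and protodesilylation under the cationic Lewis acid of step 4.

Step 2
Reactants: 3 succinyl chloride; 4 ethyltriphenylphosphonium bromide
Product: 6 2,7-bis(triphenylphosphoranylidene)octane-3,6-dione, via ethylidenetriphenylphosphorane 5 (not isolated)
Conditions: 4 (4 equiv), NaN(SiMe3)2, THF, 0 °C; then 3 (1 equiv, slow addition), −78 °C → rt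
Reagents that add atoms: none
Why: Acylation of a non-stabilised ylide by an acid chloride with transylidation: each acylphosphonium salt is deprotonated by a second equivalent of 5 to the stabilised acyl ylide, which does not react further with acid chloride. Slow addition of 3 to excess 5 at low temperature is meant to keep the second acid chloride function from cyclising onto the first acyl ylide.

Step 3
Reactants: 6 2,7-bis(triphenylphosphoranylidene)octane-3,6-dione; 7 methyl 4-oxobutanoate
Product: 8 dimethyl (4E,10E)-5,10-dimethyl-6,9-dioxotetradeca-4,10-dienedioate
Conditions: 7 (3 equiv), toluene, 100 °C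
Reagents that add atoms: none
Why: Double Wittig olefination with a carbonyl-stabilised, α-methyl ylide: such ylides react with aliphatic aldehydes on heating and place the aldehyde chain trans to the acyl group. This E geometry later becomes the cis relationship between the C10 methyl group and C6.

Step 4
Reactants: 8 dimethyl (4E,10E)-5,10-dimethyl-6,9-dioxotetradeca-4,10-dienedioate; 2 4-methyl-3-(triisopropylsilyloxy)penta-1,3-diene
Product: 9 1,4-bis[(1S,6S)-6-(3-methoxy-3-oxopropyl)-1,5,5-trimethyl-4-(triisopropylsilyloxy)cyclohex-3-en-1-yl]butane-1,4-dione (both rings A as C2=C3 silyl enol ethers; 5S,10S,17S,18S in onocerane numbering; C10 methyl cis to the C5 side chain)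
Conditions: o-tolyl-oxazaborolidinium triflimide [from α,α-diphenylprolinol, tri-o-tolylboroxine and HNTf2] (40 mol%, enantiomer chosen for the configuration of 9), 2 (5 equiv), CH2Cl2, −78 → −20 °C
Reagents that add atoms: none
Why: Proposed new method: the cationic boron Lewis acid binds each enone carbonyl and lowers its LUMO, so that the nucleophilic silyl enol ether terminus C4 attacks the β carbon C5 first and the vinyl terminus C1 then bonds to the α carbon C10, in a strongly asynchronous [4+2] cycloaddition whose stepwise limit is a Mukaiyama–Michael addition followed by collapse of the enolate onto the silyloxyallyl cation. The closest known reaction types are the strong-Lewis-acid Diels–Alder reaction of hindered 2-silyloxydienes with substituted enones, which forms vicinal quaternary and tertiary carbons, and the oxazaborolidinium-catalysed enantioselective Diels–Alder reaction of 2-silyloxybutadienes with enones; new is the combination of a fully substituted diene terminus, an acyclic E-α-methyl enone and two additions on one substrate. Ring A and ring A' each close as a six-membered cyclohexene silyl enol ether, by suprafacial [4π+2π] addition in the concerted picture or by 6-(enolexo)-endo-trig attack of the C10 enolate on C1 in the stepwise one. C10 (C18) is set relative to C5 (C17) by the E geometry of the enone, which is transferred suprafacially so that the C10 methyl group and the C6 chain end up cis; C4 carries two methyl groups and C1 none, so there is no endo/exo question. The absolute configuration comes from the catalyst, which has to expose the C5-Re/C10-Si face of each enone. The two enones are insulated by the CH2CH2 spacer and react independently, so a wrong-face event in one half gives a meso-type diastereomer that chromatography removes, which should raise the enantiomeric purity of the C2 product above the per-event selectivity. Regioselectivity (C4 to C5, the C3 oxygen 1,4 to the C9 carbonyl) is secured by the matched polarity of the partners, chemoselectivity by the saturated esters not being dienophiles, and the bulky silyl group disfavours silyl transfer, which would stop the sequence at the open Michael adduct and release an achiral silyl triflimide catalyst.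

Step 5
Reactants: 9 bis(silyl enol ether) adduct
Product: 10 1,4-bis[(1S,2S)-2-(3-methoxy-3-oxopropyl)-1,3,3-trimethyl-4-oxocyclohexyl]butane-1,4-dione
Conditions: Bu4NF, AcOH, THF, 0 °C
Reagents that add atoms: none
Why: Fluoride cleavage of the silyl enol ethers, buffered with acetic acid so that the liberated enolates are protonated at once. Ketones, esters and the quaternary centres are untouched, and no acid strong enough to cyclodehydrate the 1,4-diketone to a furan is present.

Step 6
Reactants: 10 tetraketone diester
Product: 11 1,4-bis[(1S,2S,4S)-4-hydroxy-2-(3-methoxy-3-oxopropyl)-1,3,3-trimethylcyclohexyl]butane-1,4-dione (3β,21α-diol; hydroxyl cis to the C5 side chain)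
Conditions: NaBH4, MeOH–THF, −40 → −20 °C
Reagents that add atoms: none
Why: Borohydride reduction under steric approach control: the ring ketones should react much faster than the acyclic C9/C13 ketones, which are shielded by the quaternary C10/C18, and the esters are inert at this temperature. Hydride should enter C3 from the α face, anti to the C5 side chain and remote from the C10 methyl group, which gives the 3S alcohol, equatorial in the chair that becomes ring A of the trans-decalin.

Step 7
Reactants: 11 diol
Product: 12 1,4-bis[(1S,2S,4S)-4-(tert-butyldimethylsilyloxy)-2-(3-methoxy-3-oxopropyl)-1,3,3-trimethylcyclohexyl]butane-1,4-dione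
Conditions: t-BuMe2SiCl, imidazole, DMAP (cat.), DMF, 50 °C
Reagents that add atoms: tert-butyldimethylsilyl chloride, CC(C)(C)[Si](C)(C)Cl
Why: Silylation of the hindered secondary alcohols with the chlorosilane and imidazole, conditions that do not enolise or silylate the ketones. The ethers keep the hydroxyl groups from forming titanium alkoxides in step 8 and from consuming ylide in step 9.

Step 8
Reactants: 12 bis(silyl ether) diketone diester
Product: 14 1,2-bis[(1R,4aR,6S,8aS)-6-(tert-butyldimethylsilyloxy)-5,5,8a-trimethyl-2-oxodecahydronaphthalen-1-yl]ethane (bis(silyl ether) of 3β,21α-dihydroxy-26,27-dinor-8,14-secogammacerane-8,14-dione; trans-decalins, bridge equatorial at C9 and C13), via bis(methyl enol ether) 13 (not isolated)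
Conditions: TiCl3, LiAlH4, Et3N, DME, reflux, slow addition; then 1 M HCl, THF, rt; then NaOMe, MeOH, rt
Reagents that add atoms: water, O
Why: Intramolecular titanium-mediated keto–ester coupling (McMurry type): low-valent titanium joins each ketone carbon (C9, C13) to its own ester carbon (C8, C14) through a six-membered ring and deoxygenates to the cyclic methyl enol ether 13, which aqueous acid hydrolyses to the ketone. The trans ring fusion is already fixed by C5/C10, and C9/C13 are brought by base equilibration to the natural configuration with the bridge equatorial.

Step 9
Reactants: 14 8,14-dione bis(silyl ether)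
Product: 15 1,2-bis[(1S,4aR,6S,8aR)-6-(tert-butyldimethylsilyloxy)-5,5,8a-trimethyl-2-methylidenedecahydronaphthalen-1-yl]ethane (α-onocerin bis(tert-butyldimethylsilyl) ether)
Conditions: Ph3PCH3Br, KOC(CH3)3, toluene, 90 °C
Reagents that add atoms: methylenetriphenylphosphorane, C=P(c1ccccc1)(c1ccccc1)c1ccccc1 (made in the flask from methyltriphenylphosphonium bromide, C[P+](c1ccccc1)(c1ccccc1)c1ccccc1.[Br-])
Why: Wittig methylenation of the two hindered ring ketones with excess ylide at elevated temperature, a known transformation for 8-oxodecalins of this type. Enolisation under the basic conditions can only return C9/C13 to the same, more stable configuration, and the silyl ethers are inert.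

Step 10
Reactants: 15 α-onocerin bis(silyl ether)
Product: 16 α-onocerin, (3S,5R,9S,10R,13S,17R,18R,21S)-8,14-secogammacera-8(26),14(27)-diene-3,21-diol
Conditions: Bu4NF, THF, 60 °C
Reagents that add atoms: none
Why: Fluoride-mediated cleavage of the hindered secondary silyl ethers on warming. The conditions are non-acidic, so the exocyclic alkenes should not migrate into the rings.

## Compound list

1 | 4-methylpent-1-en-3-one | C=CC(=O)C(C)C | starting material
2 | 4-methyl-3-(triisopropylsilyloxy)penta-1,3-diene | C=CC(O[Si](C(C)C)(C(C)C)C(C)C)=C(C)C | intermediate
3 | succinyl chloride | ClC(=O)CCC(Cl)=O | starting material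
4 | ethyltriphenylphosphonium bromide | CC[P+](c1ccccc1)(c1ccccc1)c1ccccc1.[Br-] | starting material
5 | ethylidenetriphenylphosphorane | CC=P(c1ccccc1)(c1ccccc1)c1ccccc1 | intermediate
6 | 2,7-bis(triphenylphosphoranylidene)octane-3,6-dione | CC(=P(c1ccccc1)(c1ccccc1)c1ccccc1)C(=O)CCC(=O)C(C)=P(c1ccccc1)(c1ccccc1)c1ccccc1 | intermediate
7 | methyl 4-oxobutanoate | COC(=O)CCC=O | starting material
8 | dimethyl (4E,10E)-5,10-dimethyl-6,9-dioxotetradeca-4,10-dienedioate | COC(=O)CC/C=C(\C)C(=O)CCC(=O)/C(C)=C/CCC(=O)OC | intermediate
9 | 1,4-bis[(1S,6S)-6-(3-methoxy-3-oxopropyl)-1,5,5-trimethyl-4-(triisopropylsilyloxy)cyclohex-3-en-1-yl]butane-1,4-dione | COC(=O)CC[C@H]1C(C)(C)C(O[Si](C(C)C)(C(C)C)C(C)C)=CC[C@]1(C)C(=O)CCC(=O)[C@@]1(C)CC=C(O[Si](C(C)C)(C(C)C)C(C)C)C(C)(C)[C@@H]1CCC(=O)OC | intermediate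
10 | 1,4-bis[(1S,2S)-2-(3-methoxy-3-oxopropyl)-1,3,3-trimethyl-4-oxocyclohexyl]butane-1,4-dione | COC(=O)CC[C@H]1C(C)(C)C(=O)CC[C@]1(C)C(=O)CCC(=O)[C@@]1(C)CCC(=O)C(C)(C)[C@@H]1CCC(=O)OC | intermediate
11 | 1,4-bis[(1S,2S,4S)-4-hydroxy-2-(3-methoxy-3-oxopropyl)-1,3,3-trimethylcyclohexyl]butane-1,4-dione | COC(=O)CC[C@H]1C(C)(C)[C@@H](O)CC[C@]1(C)C(=O)CCC(=O)[C@@]1(C)CC[C@H](O)C(C)(C)[C@@H]1CCC(=O)OC | intermediate
12 | 1,4-bis[(1S,2S,4S)-4-(tert-butyldimethylsilyloxy)-2-(3-methoxy-3-oxopropyl)-1,3,3-trimethylcyclohexyl]butane-1,4-dione | COC(=O)CC[C@H]1C(C)(C)[C@@H](O[Si](C)(C)C(C)(C)C)CC[C@]1(C)C(=O)CCC(=O)[C@@]1(C)CC[C@H](O[Si](C)(C)C(C)(C)C)C(C)(C)[C@@H]1CCC(=O)OC | intermediate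
13 | 1,2-bis[(4aR,6S,8aS)-6-(tert-butyldimethylsilyloxy)-2-methoxy-5,5,8a-trimethyl-3,4,4a,5,6,7,8,8a-octahydronaphthalen-1-yl]ethane | COC1=C(CCC2=C(OC)CC[C@H]3C(C)(C)[C@@H](O[Si](C)(C)C(C)(C)C)CC[C@]23C)[C@@]2(C)CC[C@H](O[Si](C)(C)C(C)(C)C)C(C)(C)[C@@H]2CC1 | intermediate
14 | 1,2-bis[(1R,4aR,6S,8aS)-6-(tert-butyldimethylsilyloxy)-5,5,8a-trimethyl-2-oxodecahydronaphthalen-1-yl]ethane | O=C1CC[C@H]2C(C)(C)[C@@H](O[Si](C)(C)C(C)(C)C)CC[C@]2(C)[C@H]1CC[C@H]1C(=O)CC[C@H]2C(C)(C)[C@@H](O[Si](C)(C)C(C)(C)C)CC[C@]12C | intermediate
15 | 1,2-bis[(1S,4aR,6S,8aR)-6-(tert-butyldimethylsilyloxy)-5,5,8a-trimethyl-2-methylidenedecahydronaphthalen-1-yl]ethane | C=C1CC[C@H]2C(C)(C)[C@@H](O[Si](C)(C)C(C)(C)C)CC[C@]2(C)[C@H]1CC[C@H]1C(=C)CC[C@H]2C(C)(C)[C@@H](O[Si](C)(C)C(C)(C)C)CC[C@]12C | intermediate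
16 | α-onocerin, (3S,5R,9S,10R,13S,17R,18R,21S)-8,14-secogammacera-8(26),14(27)-diene-3,21-diol | C=C1CC[C@H]2C(C)(C)[C@@H](O)CC[C@]2(C)[C@H]1CC[C@H]1C(=C)CC[C@H]2C(C)(C)[C@@H](O)CC[C@]12C | target

## Step count and least certain steps

Total: 10 steps. Longest linear sequence: 9 steps (steps 2 to 10, from succinyl chloride); step 1 is the one-step side branch.

**Step 4 (key step, proposed new method).**
- What may go wrong: insufficient reactivity or facial discrimination of the chiral Lewis acid with this very hindered diene/enone pair; stalling after the first C4–C5 bond at the open Michael stage; loss of geometry transfer through a long-lived zwitterion, which would scramble C10 relative to C5; protodesilylation of the diene; acid-induced cyclodehydration of the 1,4-diketone.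
- Fallback (known chemistry, resolution instead of catalyst control): starting from 8 and 2, the double cycloaddition is promoted by the achiral mixed Lewis acid AlBr3/AlMe3 (10:1) in toluene–CH2Cl2 at −20 → 0 °C, the established way to force hindered silyloxydienes onto hindered enones. This should give 9 together with the enantiomeric adduct F1 and the meso adduct F2 in roughly statistical proportion. The meso adduct F2 is a diastereomer and is removed on silica; the racemate is separated by preparative chromatography on a chiral stationary phase. The route is rejoined at 9.

**Step 8.**
- What may go wrong: reductive coupling of the two ketones of the 1,4-diketone with each other instead of with their esters; plain reduction of the hindered ketones by residual hydride; intermolecular coupling if the dilution is insufficient.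
- Fallback (stepwise, SmI2-based ring closure): starting from 12, LiAlH4 in THF reduces esters and ketones to the tetraol F3, and Swern oxidation gives the dialdehyde diketone F4. SmI2 (THF, t-BuOH, −78 °C) then reduces the aldehydes selectively to ketyls, which add to the neighbouring ketones in a six-membered pinacol cyclisation to the bis(8,9-diol) F5. Swern oxidation of the secondary carbinols gives the bis(α-ketol) F6. SmI2 in THF–MeOH removes the tertiary α-hydroxyl groups by reductive cleavage, and NaOMe equilibrates C9/C13. The route is rejoined at 14.

**Step 6.**
- What may go wrong: over-reduction at the C9/C13 ketones; incomplete facial selectivity, because the monocyclic ketone is conformationally mobile.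
- Fallback (catalyst control instead of substrate control): starting from 10, Corey–Bakshi–Shibata reduction with (R)-2-methyl-CBS-oxazaborolidine and BH3·SMe2 in THF at −20 °C. The catalyst distinguishes the quaternary C4 flank from the C2 methylene flank and should deliver the 3S alcohol whatever the ring conformation, while the shielded acyclic ketones bind it poorly. The route is rejoined at 11; no new compound is involved.

**Step 2.**
- What may go wrong: cyclisation of the mono-acylated ylide onto the second acid chloride function (five-membered enol lactone or 1,3-dione); ketene formation by dehydrochlorination.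
- Fallback (forms the C11–C12 bond last, replaces steps 2 and 3): starting from 7, Wittig reaction with commercial 3-(triphenylphosphoranylidene)butan-2-one in toluene at 90 °C gives methyl (4E)-5-methyl-6-oxohept-4-enoate F7. Kinetic deprotonation of its methyl ketone with LiN(i-Pr)2 in THF at −78 °C and oxidative coupling of the lithium enolate with CuCl2 (DMF–THF, −78 °C → rt) joins two molecules. The route is rejoined at 8.

**Step 9.**
- What may go wrong: enolisation of the hindered ketones by the basic ylide, leading to incomplete methylenation or aldol side reactions of the 1,6-diketone.
- Fallback (non-basic titanium methylidene chemistry): starting from 14, Takai–Lombardo methylenation with Zn, CH2Br2 and TiCl4 in THF–CH2Cl2 at 0 °C → rt, which tolerates the silyl ethers. The route is rejoined at 15; no new compound is involved.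

## Further compounds

F1 | step 4 | enantiomeric adduct, 1,4-bis[(1R,6R)-6-(3-methoxy-3-oxopropyl)-1,5,5-trimethyl-4-(triisopropylsilyloxy)cyclohex-3-en-1-yl]butane-1,4-dione | COC(=O)CC[C@@H]1C(C)(C)C(O[Si](C(C)C)(C(C)C)C(C)C)=CC[C@@]1(C)C(=O)CCC(=O)[C@]1(C)CC=C(O[Si](C(C)C)(C(C)C)C(C)C)C(C)(C)[C@H]1CCC(=O)OC
F2 | step 4 | meso adduct, one ring (1S,6S) and the other (1R,6R) | COC(=O)CC[C@H]1C(C)(C)C(O[Si](C(C)C)(C(C)C)C(C)C)=CC[C@]1(C)C(=O)CCC(=O)[C@]1(C)CC=C(O[Si](C(C)C)(C(C)C)C(C)C)C(C)(C)[C@H]1CCC(=O)OC
F3 | step 8 | tetraol, 1,4-bis[(1S,2S,4S)-4-(tert-butyldimethylsilyloxy)-2-(3-hydroxypropyl)-1,3,3-trimethylcyclohexyl]butane-1,4-diol (carbinol configuration at C9/C13 not defined) | OCCC[C@H]1C(C)(C)[C@@H](O[Si](C)(C)C(C)(C)C)CC[C@]1(C)C(O)CCC(O)[C@@]1(C)CC[C@H](O[Si](C)(C)C(C)(C)C)C(C)(C)[C@@H]1CCCO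
F4 | step 8 | dialdehyde diketone, 1,4-bis[(1S,2S,4S)-4-(tert-butyldimethylsilyloxy)-1,3,3-trimethyl-2-(3-oxopropyl)cyclohexyl]butane-1,4-dione | O=CCC[C@H]1C(C)(C)[C@@H](O[Si](C)(C)C(C)(C)C)CC[C@]1(C)C(=O)CCC(=O)[C@@]1(C)CC[C@H](O[Si](C)(C)C(C)(C)C)C(C)(C)[C@@H]1CCC=O
F5 | step 8 | bis(8,9-diol), 1,2-bis[6-(tert-butyldimethylsilyloxy)-1,2-dihydroxy-5,5,8a-trimethyldecahydronaphthalen-1-yl]ethane (configuration at C8/C9 and C13/C14 not defined) | OC1CC[C@H]2C(C)(C)[C@@H](O[Si](C)(C)C(C)(C)C)CC[C@]2(C)C1(O)CCC1(O)C(O)CC[C@H]2C(C)(C)[C@@H](O[Si](C)(C)C(C)(C)C)CC[C@]12C
F6 | step 8 | bis(α-ketol), 1,2-bis[6-(tert-butyldimethylsilyloxy)-1-hydroxy-5,5,8a-trimethyl-2-oxodecahydronaphthalen-1-yl]ethane (configuration at C9/C13 not defined) | O=C1CC[C@H]2C(C)(C)[C@@H](O[Si](C)(C)C(C)(C)C)CC[C@]2(C)C1(O)CCC1(O)C(=O)CC[C@H]2C(C)(C)[C@@H](O[Si](C)(C)C(C)(C)C)CC[C@]12C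
F0 | step 6 | none | none
F7 | step 2 | methyl (4E)-5-methyl-6-oxohept-4-enoate | COC(=O)CC/C=C(\C)C(C)=O
F0 | step 9 | none | none
A1 | alternative 1 | pentacyclic 8(14),11-diene bis(tert-butyldimethylsilyl) ether (H9 and H13 cis) | C12=C3CC[C@H]4C(C)(C)[C@@H](O[Si](C)(C)C(C)(C)C)CC[C@]4(C)[C@H]3C=C[C@H]1[C@@]1(C)CC[C@H](O[Si](C)(C)C(C)(C)C)C(C)(C)[C@@H]1CC2
A2 | alternative 1 | 14-membered macrocyclic (9E,12E)-dien-8(14)-yne bis(tert-butyldimethylsilyl) ether | C1#CCC[C@H]2C(C)(C)[C@@H](O[Si](C)(C)C(C)(C)C)CC[C@]2(C)/C=C/C=C/[C@@]2(C)CC[C@H](O[Si](C)(C)C(C)(C)C)C(C)(C)[C@@H]2CC1
A3 | alternative 2 | bis(2-allyl-2-methylcyclohexanone) with both C10 centres set, C8 and C14 as dimethyl ketals | C=CC[C@]1(C)[C@@H](CC[C@@H]2[C@@](C)(CC=C)C(=O)CCC2(OC)OC)C(OC)(OC)CCC1=O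
A4 | alternative 2 | bis(allyl enol carbonate) of the ring B diketone | C=CCOC(=O)OC1=C(C)[C@@H](CC[C@@H]2C(C)=C(OC(=O)OCC=C)CCC2(OC)OC)C(OC)(OC)CC1
A5 | alternative 3 | bis(β-keto ester) carrying both ring A units | CCOC(=O)C(CCC(C(=O)OCC)C(=O)CCC1=C(C)CC[C@H](O[Si](C)(C)C(C)(C)C)C1(C)C)C(=O)CCC1=C(C)CC[C@H](O[Si](C)(C)C(C)(C)C)C1(C)C
A6 | alternative 3 | diethyl 2,5-diacetyladipate | CCOC(=O)C(CCC(C(C)=O)C(=O)OCC)C(C)=O
A7 | alternative 3 | tert-butyl{[(1S)-3-(bromomethyl)-2,2,4-trimethylcyclohex-3-en-1-yl]oxy}dimethylsilane | BrCC1=C(C)CC[C@H](O[Si](C)(C)C(C)(C)C)C1(C)C
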